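Each flask is a closed, stirred, isothermal vessel of constant volume, charged with 1.80 equiv of reagent, and you want to know how much first product stands in it at two times.

| flask | starting material | reagent | remark | time |
|---|---|---|---|---|
| south-west | 0.067 M | 1.8 equiv | run made earlier |  |
| north-east | 0.22 M | 1.8 equiv | run made earlier |  |
| Friday's | 0.080 M | 1.80 equiv |  | 12 h |
| Tuesday's | 0.20 M | 1.80 equiv |  | 12 h |
| Thursday's | 0.30 M | 1.80 equiv |  | 12 h |
| Wednesday's | 0.60 M | 1.80 equiv |  | 12 h |
| Monday's | 0.15 M | 1.80 equiv |  | 12 h |

- south-west (time / h: first product / %, starting material / %): 3.00: 21.8, 54.5; 6.00: 27.2, 37.5; 10.0: 27.8, 24.7; 12.0: 28.8, 21.6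
- north-east (time / h: first product / %, starting material / %): 3.00: 29.1, 25.2; 6.00: 27.6, 13.8; 10.0: 24.4, 8.8; 12.0: 21.7, 7.5

(readings scatter by 0.5 percentage points)

- a reading or a percentage of first product counts all its forms, free or not
- a reading of starting material is of its free form alone

* the flasks put in order of amount of first product, in percent of the starting material charged, best first, at 12 h (Friday's / Tuesday's / Thursday's / Wednesday's / Monday's)
* the same order at 80 min (Friday's / Tuesday's / Thursday's / Wednesday's / Monday's)
* the amount of first product, in percent of the starting material charged of the flask you put first, at 12 h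
* the amount of first product, in percent of the starting material charged of the flask you put last, at 12 h

Put the earlier runs on one clock. The south-west run at 10.0 h and the north-east run at 3.00 h differ in concentration, yet concentration times time comes to 0.670 M·h and 0.660 M·h, and they read 24.7 % against 25.2 % of starting material and 27.8 % against 29.1 % of first product. So, with the equivalents held, I read percent against this product, a normalised time, and call it the dose, which for Friday's at 12 h is 0.960 M·h.

The ladder then runs in dose. On the first rung starting material goes quickly: the south-west run has 54.5 % left at 0.201 M·h. On the second, first product levels off, reading 28.8 % at 0.804 M·h, a dose that Wednesday's reaches in 1.34 h but Friday's only in 10.1 h. On the third, first product falls more slowly than it climbed: the north-east run goes from 27.6 % to 21.7 % over 1.32 M·h.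

At 12 h even Friday's, with the smallest dose, lies past that reading, so I put the smallest dose first, and interpolating gives me 28.4 %. Wednesday's, at 7.20 M·h, lies beyond the readings, so I claim for it only a place last, under 21.7 %. At 80 min the doses stop at Wednesday's 0.800 M·h, just short of the south-west run's last reading, so I reverse the order and put the largest dose first.

The forecast, for which the runs “fall on one curve”, says Friday's > Monday's > Tuesday's > Thursday's > Wednesday's at 12 h, from 28.5 % to 17 %, and Wednesday's > Thursday's > Tuesday's > Monday's > Friday's at 80 min. The flasks give Friday's > Monday's > Tuesday's > Thursday's > Wednesday's at 12 h, from 28.1 % to 16.3 %, and Wednesday's > Thursday's > Tuesday's > Monday's > Friday's at 80 min.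

    starting material + reagent → first product (k = 2.97 × 10⁻⁴ M⁻¹ s⁻¹)
    starting material + reagent → other mono adduct (k = 2.17 × 10⁻⁴ M⁻¹ s⁻¹)
    reagent + first product → bis adduct (k = 2.69 × 10⁻⁴ M⁻¹ s⁻¹)
    reagent + other mono adduct → bis adduct (k = 9.65 × 10⁻⁴ M⁻¹ s⁻¹)
    starting material + first product ⇌ idle adduct, settled at all times (K = 1.85 M⁻¹)

Friday's, at its dose of 0.960 M·h, gives 28.1 % against my 28.4 %. Left to 50 h, Friday's reaches a dose of 4.00 M·h, close to the 3.60 M·h of Thursday's, and holds 19.2 % of first product against 20.2 % for Thursday's at 12 h. The passing of reagent + first product into bis adduct is the largest single effect on Wednesday's: without that step, first product in Wednesday's at 12 h stands at 57.4 % rather than 16.3 %.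

The data are simulated for an exercise; noise was put on by code.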